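The runs were generated by integration from invented constants, and the scatter is random.

1430 turnovers per catalyst charged are what this flask owes: its charge of left-handed substrate over its charge of free catalyst. The single-handed catalyst has to make them before the right-handed substrate is left nearly alone.

- violet: left-handed substrate 0.30 M; right-handed substrate 0.30 M; solid reagent 0.45 M; free catalyst 0.32 mM; run made earlier
- flask: left-handed substrate 0.30 M; solid reagent 0.450 M; free catalyst 0.21 mM; right-handed substrate 0.30 M; time 4.0 h

violet run (percent of the left-handed substrate and right-handed substrate together charged)

| time / min | right-handed substrate / % | left-handed substrate / % | left-handed product / % |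
|---|---|---|---|
| 4.00 | 50.1 | 49.6 | 1.1 |
| 12.0 | 49.3 | 46.0 | 4.5 |
| 20.0 | 50.6 | 40.2 | 9.6 |
| 30.0 | 48.8 | 32.6 | 17.1 |
| 40.0 | 51.0 | 27.1 | 25.0 |
| 60.0 | 49.5 | 10.4 | 39.9 |
| 80.0 | 48.7 | 1.3 | 48.7 |

(each reading ± 0.5 percentage points)

* whether the excess of right-handed substrate over left-handed substrate among what is left of the two reaches 98 % by 4.0 h (no / yes)
* the highest excess of right-handed substrate over left-handed substrate among what is left of the two up to 4.0 h

- free catalyst is single-handed; left-handed substrate and right-handed substrate are mirror images of each other, charged as a racemate, each of them at the stated concentration
- solid, in amounts per volume of the solution: solid reagent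
- the numbers in the tables scatter with a standard deviation of 0.5 percentage points
- steps under discussion: free catalyst + left-handed substrate <-> catalyst intermediate A; free catalyst + right-handed substrate <-> catalyst intermediate B; partner + catalyst intermediate A -> free catalyst + left-handed product; partner + catalyst intermediate B -> free catalyst + right-handed product; 2 free catalyst <-> resting dimer; partner <-> dormant form; solid reagent <-> partner
- at the start none of the solid reagent is in solution
- no earlier run changes the charge of free catalyst; that part of a forecast is a guess

The violet run supplies the clock. Its last left-handed product reading, over its time, gives the turnover speed (turnover frequency), the turnovers per catalyst charged per hour, averaged over the run: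

speed = product fraction × both substrates charged / catalyst charged / time = 685 /h

The first setting is the catalyst charge, cut to 65.6 % of violet's. At constant speed that stretches the hours, and my own reckoning gives:

time for the flask = turnovers owed / speed = 2.09 h

Constant speed is a guess, since no earlier run changes the catalyst charge.

The second setting is the solid reagent, charged as in violet. One partner goes per turnover, so the left-handed substrate calls on 66.7 % of the solid reagent charged, with partner passing into the dormant form not counted.

The third is time. The 4.0 h allowed exceeds the reckoned time by 1.91 h, and that margin has to cover the tail. The wanted excess means left-handed substrate at 1.01 % of the right-handed substrate left, while violet's last readings gave 2.67 %. My answer is yes.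

The forecast says yes, with a top of 99.9 % (range 98.5 % to 100 %): “Even if the right-handed substrate then reacts slowly, the ratio keeps improving”.

The flask gives yes, with a top of >99.9 %. It reached the wanted excess at 1.73 h, with right-handed substrate at 48.2 % of both substrates charged.

    free catalyst + left-handed substrate ⇌ catalyst intermediate A (K = 96.0 /M, k = 1.20 × 10⁵ /M/h)
    free catalyst + right-handed substrate ⇌ catalyst intermediate B (K = 0.790 /M, k = 72000 /M/h)
    partner + catalyst intermediate A → free catalyst + left-handed product (k = 17000 /M/h)
    partner + catalyst intermediate B → free catalyst + right-handed product (k = 7700 /M/h)
    2 free catalyst ⇌ resting dimer, settled at all times (K = 2200 /M)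
    partner ⇌ dormant form (K = 6.20, k = 0.570 /h)
    solid reagent ⇌ partner, rate k7*(cs7 - [partner]) while solid is left; crystals form when [partner] > cs7 (solubility = 0.290 M, k = 1.40 /h)

The flask's turnover speed averaged up to 2.00 h, with left-handed product at 49.9 %, stood at 713 /h, the violet run's average up to its last reading having been 685 /h.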